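## Analysis of the target

The target is a flavanone (a 2-aryl-chroman-4-one) in which ring A is a benzene ring with a free hydroxyl at C7 and ring C is the six-membered heterocycle O1–C2–C3–C4(=O)–C4a–C8a. Ring B, attached at C2, is a 4-hydroxyphenyl ring flanked at C3' and C5' by two linear 3-methylbut-2-enyl (prenyl) groups. There is one stereocentre, C2, with S configuration; it is benzylic to ring B, bonded to O1, and β to the C4 carbonyl. That position is what makes it fragile: base opens ring C by retro-oxa-Michael elimination of the O1 phenoxide, and acid can ionise the C2–O1 bond, helped by the para oxygen of ring B; either path racemises C2. The prenyl alkenes are a second liability: they cyclise onto the neighbouring phenol under strong acid, are attacked by electrophilic oxidants and halogens, and can take part in hydrogenation or metathesis. The difficulty is therefore threefold: setting C2 in high enantiomeric purity, keeping it, and placing two linear prenyl groups ortho to one phenol, with all late chemistry selective in their presence. The strategy rests on the C3–C4 bond of ring C, which is remote from O1 and from C2. If it is made as an alkene, C2 is only an allylic, benzylic ether carbon with no carbonyl next to it, ring C can be closed between a vinyl group on C4a and a vinyl group on C2, and the C4 carbonyl can be added last.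

## Retrosynthetic reasoning

**20 from 17.** The two phenols at C7 and C4' are revealed last from their methoxymethyl acetals. Acetals are chosen because they survive base, hydride, organozinc and the three transition-metal steps, and come off under mild acid, the only medium in which the finished flavanone does not open by elimination.

**17 from 16.** The C4 carbonyl is traced back to the C3=C4 alkene of 2H-chromene 16. This is the disconnection that removes the racemisation problem: as long as C4 is an alkene carbon, C2 has no enolisable neighbour. The forward Wacker-type oxidation has to put oxygen on C4 and not on C3, leave the two trisubstituted alkenes alone, and not ionise the C2–O1 bond.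

**16 from 15.** The C3=C4 bond is cut by ring-closing metathesis, giving diene 15 with a vinyl group on C4a and a vinyl group on C2. The cut is made here and not at C2–O1 or C2–C3 because it is the only ring bond whose formation leaves C2 entirely untouched, and the reaction is neutral. The forward step must engage the two terminal alkenes and ignore the two prenyl groups.

**15 from 3 and 13.** The C2–O1 bond is cut next. This divides the molecule into a ring A phenol 3 and an achiral, linear ring B cinnamyl carbonate 13, and it creates the stereocentre in the same event. The forward reaction is a branch-selective, enantioselective iridium-catalysed allylic etherification, which must deliver the S ether at the aryl-bearing allyl terminus.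

**3 from 2 from 1.** The vinyl group of 3 comes from the formyl group of 2 by Wittig methylenation, and 2 from 1 by selective acetalisation of the 4-hydroxyl. The 2-hydroxyl is hydrogen-bonded to the formyl group, so no protecting-group differentiation is needed.

**13 from 12 from 10.** The carbonate is made from allylic alcohol 12, which comes from enoate 10 by aluminium hydride reduction, passing through enal 11.

**10 from 6 and 7.** Both aryl–CH2 bonds of the prenyl groups are cut, leading to dibromide 6 and two equivalents of prenyl bromide 7, which is used as its zinc reagent 8; the coupling passes through the mono-coupled bromide 9. The bromine atoms fix the prenyl positions, so O- versus C-alkylation is not an issue, and the forward Negishi coupling must deliver the linear allyl isomer twice.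

**6 from 5 from 4.** The enoate is made by Horner–Wadsworth–Emmons olefination of aldehyde 5, the acetal of purchased dibromophenol 4. The olefination is placed before the coupling because a formyl group would not tolerate an allylzinc reagent.

## Alternatives that were turned down

**Alternative 1:** Rings A and C are both opened, cutting C4a–C8a, C5–C6 and C7–C8. The precursors are the chiral diyne A2, with an ynol ether on the C2 oxygen and a silyl alkyne beyond a silyloxy-bearing C4, and the alkynylboronate A3. The catalyst Cp*RuCl(cod) would trimerise the three alkynes to the flavan A1. In its favour, three C–C bonds and two rings form in one step, and the boryl group marks C7 for the phenol; on bonds per step it is clearly stronger than the chosen route. Against it, the ring A it builds is a plain resorcinol pattern that can be bought. A2 carries a benzylic alkynyl ether, which is prone to hydrolysis and sigmatropic rearrangement. The C2 stereocentre must still be made separately beforehand. Insertion of A3 must be regioselective, and this catalyst class also couples alkynes with alkenes such as the prenyl groups. After A1, oxidation of C–B, removal of the C5 silyl group, oxidation at C4 and two deprotections remain. The chosen route makes one bond in its key step but from simple precursors, with predictable selectivity and only two steps afterwards.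

**Alternative 2:** The C2–C3 bond is cut, leading back to the racemic enol acetal A5. A chiral Brønsted acid would open the acetal at C2, and the freed enol carbon would recombine with the oxocarbenium ion to give the silyl-protected flavanone A4. In its favour, ring C, the stereocentre and the C4 carbonyl form together from a racemate, only desilylation follows, and there is no question of where the carbonyl ends up. On step economy after the key step and on carbonyl regiochemistry it is stronger than the chosen route. Against it, facial control must come from a chiral counter-anion paired with an oxocarbenium ion that the para-oxygenated ring B stabilises strongly; such a long-lived, loosely paired cation discriminates poorly between faces. The product A4 also retains the easily ionised benzylic C2–O1 bond next to a ketone, so the acid that forms it can re-ionise it and erode the enantiomeric purity, and the prenyl groups are exposed to strong acid. The chosen route costs two more steps but sets C2 with a catalyst class of proven reach on cinnamyl carbonates and then keeps it away from any carbonyl until the penultimate step.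

**Alternative 3:** Ring B is opened at C2'–C3' and C5'–C6', giving the symmetrical ketone A7 and the diformylacetate A8. A double aldol condensation with aromatisation would give the benzoate A6. In its favour, both prenyl groups are placed by construction, with no O- versus C-alkylation or linear versus branched issue; on that single point it is stronger than the palladium-catalysed coupling used here. Against it, it solves only the ring B substitution pattern and contributes nothing to ring C or to C2. A7 needs its own synthesis, A8 is fragile under the basic conditions in which a dialkyl ketone also self-condenses, and A6 arrives as a benzoate that must be reduced and homologated before it reaches the stage of enoate 10. The chosen route reaches the same pattern in one coupling step from a purchased dibromide and spends its key step on the bond that actually protects the stereocentre.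

Key step: step 9

Assumption: the (Sa,Sc,Sc) phosphoramidite is taken to give the S ether, following the usual sense of this catalyst family with aryl-substituted allyl carbonates and heteroatom nucleophiles; if the first run shows the opposite sense, the mirror-image ligand is used and nothing else changes.

Assumption: compound 4 is taken as purchased; it is the dibromination product of 4-hydroxybenzaldehyde.

## Route

Step 1
Reactants: 1 2,4-dihydroxybenzaldehyde
Product: 2 2-hydroxy-4-(methoxymethoxy)benzaldehyde
Conditions: MOMCl (1.05 equiv), K2CO3, acetone, 0 °C to rt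
Reagents that add atoms: chloromethyl methyl ether, COCCl
Why: Williamson-type O-alkylation; the 2-hydroxyl is tied up in a hydrogen bond to the formyl group and is the poorer nucleophile under carbonate conditions, so only the 4-hydroxyl should be acetalised.

Step 2
Reactants: 2 2-hydroxy-4-(methoxymethoxy)benzaldehyde
Product: 3 5-(methoxymethoxy)-2-vinylphenol
Conditions: Ph3PCH3Br (2.5 equiv), KOt-Bu (2.5 equiv), THF, 0 °C to rt; aq NH4Cl
Reagents that add atoms: methyltriphenylphosphonium bromide, C[P+](c1ccccc1)(c1ccccc1)c1ccccc1.[Br-]
Why: Wittig methylenation; one equivalent of ylide is consumed by the phenol and the rest olefinates the formyl group of the phenoxide, the acetal being inert to base; the electron-rich vinylphenol should be used promptly because acid traces oligomerise it.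

Step 3
Reactants: 4 3,5-dibromo-4-hydroxybenzaldehyde
Product: 5 3,5-dibromo-4-(methoxymethoxy)benzaldehyde
Conditions: MOMCl, i-Pr2NEt, CH2Cl2, 0 °C to rt
Reagents that add atoms: chloromethyl methyl ether, COCCl
Why: O-alkylation of an acidic phenol with a very reactive α-chloro ether; the small electrophile should overcome the hindrance of the two ortho bromine atoms.

Step 4
Reactants: 5 3,5-dibromo-4-(methoxymethoxy)benzaldehyde
Product: 6 ethyl (2E)-3-[3,5-dibromo-4-(methoxymethoxy)phenyl]prop-2-enoate
Conditions: (EtO)2P(O)CH2CO2Et, NaH, THF, 0 °C to rt
Reagents that add atoms: triethyl phosphonoacetate, CCOC(=O)CP(=O)(OCC)OCC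
Why: Horner–Wadsworth–Emmons olefination of an aromatic aldehyde with a stabilised phosphonate, which should give the E enoate; it also removes the formyl group before the allylzinc reagent of step 5 is used.

Step 5
Reactants: 6 ethyl (2E)-3-[3,5-dibromo-4-(methoxymethoxy)phenyl]prop-2-enoate; 7 prenyl bromide (1-bromo-3-methylbut-2-ene)
Product: 10 ethyl (2E)-3-[4-(methoxymethoxy)-3,5-bis(3-methylbut-2-en-1-yl)phenyl]prop-2-enoate, via (3-methylbut-2-en-1-yl)zinc bromide 8 (not isolated), via the monoprenylated bromo ester 9 (not isolated)
Conditions: 7 (3 equiv), Zn dust (4.5 equiv), LiCl (3.3 equiv), THF, 0 °C to rt; then 6 (1 equiv), Pd(OAc)2 (4 mol %), CPhos (8 mol %), THF, rt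
Reagents that add atoms: prenyl bromide (the second equivalent of 7, which supplies the second prenyl group), CC(C)=CCBr
Why: Negishi cross-coupling carried out twice on one ring, so that two equivalents of zinc reagent 8 are consumed, one for each C–Br bond, the second coupling running through bromide 9; zerovalent palladium inserts into each C–Br bond (activated by the para enoate), transmetalation gives an aryl(prenyl)palladium species, and the bulky biarylphosphine should force reductive elimination at the unsubstituted allyl terminus, giving the linear prenyl group. Allylzinc halides tolerate esters and enoates at room temperature.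

Step 6
Reactants: 10 ethyl (2E)-3-[4-(methoxymethoxy)-3,5-bis(3-methylbut-2-en-1-yl)phenyl]prop-2-enoate
Product: 12 (2E)-3-[4-(methoxymethoxy)-3,5-bis(3-methylbut-2-en-1-yl)phenyl]prop-2-en-1-ol, via the enal 11 (not isolated)
Conditions: i-Bu2AlH (2.5 equiv), CH2Cl2, −78 to −20 °C; aq KNaC4H4O6
Reagents that add atoms: none
Why: 1,2-reduction of an enoate by an electrophilic aluminium hydride; the aldehyde formed first is reduced faster than the ester, so the reaction should run through to the allylic alcohol without conjugate reduction and without touching the alkenes or the acetal.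

Step 7
Reactants: 12 (2E)-3-[4-(methoxymethoxy)-3,5-bis(3-methylbut-2-en-1-yl)phenyl]prop-2-en-1-ol
Product: 13 ethyl (2E)-3-[4-(methoxymethoxy)-3,5-bis(3-methylbut-2-en-1-yl)phenyl]prop-2-en-1-yl carbonate
Conditions: ClCO2Et, pyridine, CH2Cl2, 0 °C
Reagents that add atoms: ethyl chloroformate, CCOC(=O)Cl
Why: acylation of a primary allylic alcohol; the ethyl carbonate is chosen so that the ethoxide released in step 8 can only regenerate the same carbonate.

Step 8
Reactants: 3 5-(methoxymethoxy)-2-vinylphenol; 13 ethyl (2E)-3-[4-(methoxymethoxy)-3,5-bis(3-methylbut-2-en-1-yl)phenyl]prop-2-en-1-yl carbonate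
Product: 15 2-{[(1S)-1-[4-(methoxymethoxy)-3,5-bis(3-methylbut-2-en-1-yl)phenyl]prop-2-en-1-yl]oxy}-4-(methoxymethoxy)-1-vinylbenzene, via lithium 5-(methoxymethoxy)-2-vinylphenoxide 14 (not isolated)
Conditions: 3, LiN(SiMe3)2, THF, 0 °C; [Ir(cod)Cl]2 (2 mol %), (Sa,Sc,Sc)-binaphthol-derived N,N-bis(1-phenylethyl)phosphoramidite (4 mol %), n-PrNH2 pre-activation; 13, THF, 25–40 °C
Reagents that add atoms: none
Why: iridium-catalysed asymmetric allylic etherification; the cyclometalated iridium phosphoramidite ionises the carbonate to a π-allyl complex, and the phenoxide attacks the aryl-substituted terminus anti to the metal, which is the intrinsic branch preference of this catalyst; the ligand fixes which allyl face is bound and so should set C2 as S from the achiral linear carbonate, and the reaction is stopped at full conversion to keep the product from re-ionising.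

Step 9
Reactants: 15 2-{[(1S)-1-[4-(methoxymethoxy)-3,5-bis(3-methylbut-2-en-1-yl)phenyl]prop-2-en-1-yl]oxy}-4-(methoxymethoxy)-1-vinylbenzene
Product: 16 (2S)-7-(methoxymethoxy)-2-[4-(methoxymethoxy)-3,5-bis(3-methylbut-2-en-1-yl)phenyl]-2H-chromene
Conditions: (H2IMes)(PCy3)Cl2Ru=CHPh (second-generation Grubbs catalyst, 3–5 mol %), 1,4-benzoquinone (10 mol %), CH2Cl2 (0.01 M), 40 °C, argon purge, dark
Reagents that add atoms: none
Why: Ring-closing olefin metathesis of the kind established for turning allyl 2-vinylphenyl ethers into 2H-chromenes. The ruthenium benzylidene exchanges onto one of the two monosubstituted alkenes of 15, most readily the unhindered, electron-rich styrenic vinyl group, and the new alkylidene undergoes intramolecular [2+2] cycloaddition with the other vinyl group. Cycloreversion of the ruthenacyclobutane releases the C3=C4 double bond, and the remaining methylidene carries the chain with loss of ethylene, whose removal in the argon stream drives the closure. Ring C is thus closed as a six-membered ring by joining C3 to C4, the cis geometry of the new alkene being imposed by the ring. No stereocentre is formed; C2 is an allylic, benzylic ether carbon that takes no part and cannot epimerise under these neutral conditions. The selectivity needed is for the two terminal vinyl groups over the two trisubstituted prenyl alkenes, and it should be secured by the much lower rate at which this catalyst engages trisubstituted alkenes, by the kinetic advantage of an intramolecular six-membered closure, and by high dilution with a short reaction time. Benzoquinone intercepts ruthenium hydrides, so the product should not drift to the conjugated 4H-chromene, and exclusion of light keeps the 2H-chromene from electrocyclic ring opening.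

Step 10
Reactants: 16 (2S)-7-(methoxymethoxy)-2-[4-(methoxymethoxy)-3,5-bis(3-methylbut-2-en-1-yl)phenyl]-2H-chromene
Product: 17 (2S)-7-(methoxymethoxy)-2-[4-(methoxymethoxy)-3,5-bis(3-methylbut-2-en-1-yl)phenyl]-2,3-dihydro-4H-chromen-4-one
Conditions: Pd(quinox)Cl2 (5 mol %; quinox = 2-(4,5-dihydrooxazol-2-yl)quinoline), AgSbF6 (12 mol %), 70% aq t-BuOOH (10 equiv), CH2Cl2, 0 °C to rt, dark
Reagents that add atoms: tert-butyl hydroperoxide, CC(C)(C)OO
Why: Proposed new method: a Wacker-type oxidation has not been shown to convert a 2-aryl-2H-chromene into a chroman-4-one; the closest known reaction type is the tert-butyl hydroperoxide Wacker oxidation of styrenes and of internal alkenes bearing an allylic oxygen, in which cationic divalent palladium delivers its tert-butylperoxide ligand to the carbon that best supports positive charge and the ketone forms by a 1,2-hydride shift with O–O cleavage; here C4 is benzylic to a ring with oxygen ortho and para to it while C3 is deactivated by the adjacent C2–O1 bond, so oxygen should enter at C4, the hindered prenyl alkenes should not compete for the metal, and because neither zerovalent palladium nor a palladium hydride is formed the allylic ether at C2 should be neither ionised nor isomerised.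

Step 11
Reactants: 17 (2S)-7-(methoxymethoxy)-2-[4-(methoxymethoxy)-3,5-bis(3-methylbut-2-en-1-yl)phenyl]-2,3-dihydro-4H-chromen-4-one
Product: 20 (2S)-7-hydroxy-2-[4-hydroxy-3,5-bis(3-methylbut-2-en-1-yl)phenyl]-2,3-dihydro-4H-chromen-4-one, via the 7-hydroxy monoacetal 18 (not isolated), via the 4'-hydroxy monoacetal 19 (not isolated)
Conditions: 3 M aq HCl (5 equiv), MeOH, 25–40 °C, monitored and stopped at full conversion
Reagents that add atoms: none
Why: acid-catalysed acetal methanolysis through an oxocarbenium ion; without base ring C cannot open by the elimination pathway, so C2 should keep its configuration, and dilute acid for a short time should leave the prenyl groups uncyclised.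

## Compound list

1 | 2,4-dihydroxybenzaldehyde | O=Cc1ccc(O)cc1O | starting material
2 | 2-hydroxy-4-(methoxymethoxy)benzaldehyde | COCOc1ccc(C=O)c(O)c1 | intermediate
3 | 5-(methoxymethoxy)-2-vinylphenol | COCOc1ccc(C=C)c(O)c1 | intermediate
4 | 3,5-dibromo-4-hydroxybenzaldehyde | O=Cc1cc(Br)c(O)c(Br)c1 | starting material
5 | 3,5-dibromo-4-(methoxymethoxy)benzaldehyde | COCOc1c(Br)cc(C=O)cc1Br | intermediate
6 | ethyl (2E)-3-[3,5-dibromo-4-(methoxymethoxy)phenyl]prop-2-enoate | CCOC(=O)/C=C/c1cc(Br)c(OCOC)c(Br)c1 | intermediate
7 | prenyl bromide (1-bromo-3-methylbut-2-ene) | CC(C)=CCBr | starting material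
8 | (3-methylbut-2-en-1-yl)zinc bromide | CC(C)=CC[Zn]Br | intermediate (not isolated)
9 | ethyl (2E)-3-[3-bromo-4-(methoxymethoxy)-5-(3-methylbut-2-en-1-yl)phenyl]prop-2-enoate | CCOC(=O)/C=C/c1cc(Br)c(OCOC)c(CC=C(C)C)c1 | intermediate (not isolated)
10 | ethyl (2E)-3-[4-(methoxymethoxy)-3,5-bis(3-methylbut-2-en-1-yl)phenyl]prop-2-enoate | CCOC(=O)/C=C/c1cc(CC=C(C)C)c(OCOC)c(CC=C(C)C)c1 | intermediate
11 | (2E)-3-[4-(methoxymethoxy)-3,5-bis(3-methylbut-2-en-1-yl)phenyl]prop-2-enal | O=C/C=C/c1cc(CC=C(C)C)c(OCOC)c(CC=C(C)C)c1 | intermediate (not isolated)
12 | (2E)-3-[4-(methoxymethoxy)-3,5-bis(3-methylbut-2-en-1-yl)phenyl]prop-2-en-1-ol | OC/C=C/c1cc(CC=C(C)C)c(OCOC)c(CC=C(C)C)c1 | intermediate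
13 | ethyl (2E)-3-[4-(methoxymethoxy)-3,5-bis(3-methylbut-2-en-1-yl)phenyl]prop-2-en-1-yl carbonate | CCOC(=O)OC/C=C/c1cc(CC=C(C)C)c(OCOC)c(CC=C(C)C)c1 | intermediate
14 | lithium 5-(methoxymethoxy)-2-vinylphenoxide | [Li+].[O-]c1cc(OCOC)ccc1C=C | intermediate (not isolated)
15 | 2-{[(1S)-1-[4-(methoxymethoxy)-3,5-bis(3-methylbut-2-en-1-yl)phenyl]prop-2-en-1-yl]oxy}-4-(methoxymethoxy)-1-vinylbenzene | CC(C)=CCc1cc([C@@H](Oc2cc(OCOC)ccc2C=C)C=C)cc(CC=C(C)C)c1OCOC | intermediate
16 | (2S)-7-(methoxymethoxy)-2-[4-(methoxymethoxy)-3,5-bis(3-methylbut-2-en-1-yl)phenyl]-2H-chromene | CC(C)=CCc1cc([C@@H]2C=Cc3ccc(OCOC)cc3O2)cc(CC=C(C)C)c1OCOC | intermediate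
17 | (2S)-7-(methoxymethoxy)-2-[4-(methoxymethoxy)-3,5-bis(3-methylbut-2-en-1-yl)phenyl]-2,3-dihydro-4H-chromen-4-one | CC(C)=CCc1cc([C@@H]2CC(=O)c3ccc(OCOC)cc3O2)cc(CC=C(C)C)c1OCOC | intermediate
18 | (2S)-7-hydroxy-2-[4-(methoxymethoxy)-3,5-bis(3-methylbut-2-en-1-yl)phenyl]-2,3-dihydro-4H-chromen-4-one | CC(C)=CCc1cc([C@@H]2CC(=O)c3ccc(O)cc3O2)cc(CC=C(C)C)c1OCOC | intermediate (not isolated)
19 | (2S)-2-[4-hydroxy-3,5-bis(3-methylbut-2-en-1-yl)phenyl]-7-(methoxymethoxy)-2,3-dihydro-4H-chromen-4-one | CC(C)=CCc1cc([C@@H]2CC(=O)c3ccc(OCOC)cc3O2)cc(CC=C(C)C)c1O | intermediate (not isolated)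
20 | (2S)-7-hydroxy-2-[4-hydroxy-3,5-bis(3-methylbut-2-en-1-yl)phenyl]-2,3-dihydro-4H-chromen-4-one | CC(C)=CCc1cc([C@@H]2CC(=O)c3ccc(O)cc3O2)cc(CC=C(C)C)c1O | target

## Step count and least certain steps

Total: 11 steps. Longest linear sequence: 9 steps (steps 3 to 11, from 4 to 20); the ring A branch (steps 1 and 2) joins at step 8.

**Step 10 (no direct precedent).** The most likely failure is delivery of oxygen to C3 instead of C4, because palladium's preference for sitting on a benzylic carbon can compete with the charge-based preference for attack at C4. Further risks are Lewis-acid ionisation of the C2–O1 bond, with ring opening and racemisation, and radical peroxidation at the allylic CH2 groups of the prenyl chains. The fallback uses known chemistry and brings the C4 oxygen in with ring A while still closing ring C across C3–C4. It sets out from carbonate 13. Purchased 1-(2,4-dihydroxyphenyl)ethanone F1 is protected selectively (MOMCl, K2CO3, acetone) as 1-[2-hydroxy-4-(methoxymethoxy)phenyl]ethanone F2. The lithium phenoxide of F2 is coupled with 13 under the conditions of step 8 to give the (S)-aryl ether ketone F3. Its kinetic enolate (KN(SiMe3)2, THF, −78 °C) is silylated with t-BuMe2SiCl to the silyl enol ether F4. Ring-closing metathesis of the terminal vinyl group onto the enol ether, with the catalyst of step 9, gives the cyclic silyl enol ether F5. HF·pyridine in THF at 0 °C protonates C3 and frees the ketone without an enolate being formed, and the route is rejoined at 17.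

**Step 9 (key step).** What may go wrong is slow turnover if the catalyst rests as a chelated ortho-alkoxybenzylidene. Prolonged reaction would then allow hydride-induced migration of the double bond to the 4H-chromene (destroying C2), loss of isobutene from the prenyl groups by cross-metathesis, and light-induced electrocyclic opening of the product with racemisation. The fallback builds ring C without metathesis. It sets out from 2 and 12. Alcohol 12 is oxidised with MnO2 to enal 11, here isolated. Aldehydes 2 and 11 are condensed under an α,α-diphenylprolinol trimethylsilyl ether catalyst (toluene, rt; the catalyst antipode chosen for the required sense) by oxa-Michael addition and intramolecular aldol condensation. This gives (2R)-7-(methoxymethoxy)-2-[4-(methoxymethoxy)-3,5-bis(3-methylbut-2-en-1-yl)phenyl]-2H-chromene-3-carbaldehyde F6. Its R descriptor denotes the same spatial arrangement as S in 16, because the formyl-bearing C3 outranks ring B. Decarbonylation with RhCl(PPh3)3 (1 equiv, toluene, 80 °C) removes the formyl group and returns to the route at 16.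

**Step 8.** The electron-rich product can be re-ionised by the catalyst, which would erode both the enantiomeric purity and the branch selectivity; the ortho-substituted phenoxide may also react slowly. The fallback makes the aryl–oxygen bond instead of the allyl–oxygen bond and takes the stereocentre from an epoxidation. It sets out from 12. Sharpless epoxidation (Ti(Oi-Pr)4, D-(−)-diisopropyl tartrate, t-BuOOH, 4 Å sieves, CH2Cl2, −20 °C) should oxidise only the allylic-alcohol alkene. This gives [(2R,3R)-3-[4-(methoxymethoxy)-3,5-bis(3-methylbut-2-en-1-yl)phenyl]oxiran-2-yl]methanol F7. I2, PPh3 and imidazole convert it into the epoxy iodide F8. Zinc dust in ethanol opens F8 reductively to (1S)-1-[4-(methoxymethoxy)-3,5-bis(3-methylbut-2-en-1-yl)phenyl]prop-2-en-1-ol F9, with the benzylic C–O bond intact. Purchased 2-fluoro-4-hydroxybenzaldehyde F10 is protected (MOMCl, i-Pr2NEt) as 2-fluoro-4-(methoxymethoxy)benzaldehyde F11. The sodium alkoxide of F9 (NaH, DMF, 0 °C to rt) displaces the fluoride activated by the ortho formyl group, giving the (S)-aryloxybenzaldehyde F12. Wittig methylenation as in step 2 rejoins the route at 15.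

**Step 5.** The twofold coupling may stall after the first bromide, leaving the hindered second C–Br bond untouched, or give protodebromination; some coupling at the tertiary allyl terminus would give a reverse-prenyl isomer; and the allylzinc reagent may add to the enoate. The fallback attaches the prenyl groups by phenoxide C-alkylation and the acrylate by a Heck reaction. It sets out from 7 and purchased 4-iodophenol F13. The sodium phenoxide in toluene (NaH, 7 in excess, 0 °C to rt) is alkylated at both ortho carbons to give 4-iodo-2,6-bis(3-methylbut-2-en-1-yl)phenol F14, separated from mono- and O-alkylated material. MOMCl and i-Pr2NEt give 5-iodo-2-(methoxymethoxy)-1,3-bis(3-methylbut-2-en-1-yl)benzene F15. Heck coupling with ethyl acrylate (Pd(OAc)2, P(o-tol)3, Et3N, DMF, 80 °C) returns to the route at 10.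

## Further compounds

F1 | step 10 | 1-(2,4-dihydroxyphenyl)ethanone (purchased) | CC(=O)c1ccc(O)cc1O
F2 | step 10 | 1-[2-hydroxy-4-(methoxymethoxy)phenyl]ethanone | CC(=O)c1ccc(OCOC)cc1O
F3 | step 10 | 1-[2-{[(1S)-1-[4-(methoxymethoxy)-3,5-bis(3-methylbut-2-en-1-yl)phenyl]prop-2-en-1-yl]oxy}-4-(methoxymethoxy)phenyl]ethanone | CC(C)=CCc1cc([C@@H](Oc2cc(OCOC)ccc2C(C)=O)C=C)cc(CC=C(C)C)c1OCOC
F4 | step 10 | tert-butyl{[1-(2-{[(1S)-1-[4-(methoxymethoxy)-3,5-bis(3-methylbut-2-en-1-yl)phenyl]prop-2-en-1-yl]oxy}-4-(methoxymethoxy)phenyl)ethenyl]oxy}dimethylsilane | CC(C)=CCc1cc([C@@H](Oc2cc(OCOC)ccc2C(=C)O[Si](C)(C)C(C)(C)C)C=C)cc(CC=C(C)C)c1OCOC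
F5 | step 10 | (2S)-4-[(tert-butyldimethylsilyl)oxy]-7-(methoxymethoxy)-2-[4-(methoxymethoxy)-3,5-bis(3-methylbut-2-en-1-yl)phenyl]-2H-chromene | CC(C)=CCc1cc([C@@H]2C=C(O[Si](C)(C)C(C)(C)C)c3ccc(OCOC)cc3O2)cc(CC=C(C)C)c1OCOC
F6 | step 9 | (2R)-7-(methoxymethoxy)-2-[4-(methoxymethoxy)-3,5-bis(3-methylbut-2-en-1-yl)phenyl]-2H-chromene-3-carbaldehyde | CC(C)=CCc1cc([C@@H]2C(C=O)=Cc3ccc(OCOC)cc3O2)cc(CC=C(C)C)c1OCOC
F7 | step 8 | [(2R,3R)-3-[4-(methoxymethoxy)-3,5-bis(3-methylbut-2-en-1-yl)phenyl]oxiran-2-yl]methanol | OC[C@H]1O[C@@H]1c1cc(CC=C(C)C)c(OCOC)c(CC=C(C)C)c1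
F8 | step 8 | (2S,3R)-2-(iodomethyl)-3-[4-(methoxymethoxy)-3,5-bis(3-methylbut-2-en-1-yl)phenyl]oxirane | IC[C@H]1O[C@@H]1c1cc(CC=C(C)C)c(OCOC)c(CC=C(C)C)c1
F9 | step 8 | (1S)-1-[4-(methoxymethoxy)-3,5-bis(3-methylbut-2-en-1-yl)phenyl]prop-2-en-1-ol | CC(C)=CCc1cc([C@@H](O)C=C)cc(CC=C(C)C)c1OCOC
F10 | step 8 | 2-fluoro-4-hydroxybenzaldehyde (purchased) | O=Cc1ccc(O)cc1F
F11 | step 8 | 2-fluoro-4-(methoxymethoxy)benzaldehyde | COCOc1ccc(C=O)c(F)c1
F12 | step 8 | 2-{[(1S)-1-[4-(methoxymethoxy)-3,5-bis(3-methylbut-2-en-1-yl)phenyl]prop-2-en-1-yl]oxy}-4-(methoxymethoxy)benzaldehyde | CC(C)=CCc1cc([C@@H](Oc2cc(OCOC)ccc2C=O)C=C)cc(CC=C(C)C)c1OCOC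
F13 | step 5 | 4-iodophenol (purchased) | Oc1ccc(I)cc1
F14 | step 5 | 4-iodo-2,6-bis(3-methylbut-2-en-1-yl)phenol | CC(C)=CCc1cc(I)cc(CC=C(C)C)c1O
F15 | step 5 | 5-iodo-2-(methoxymethoxy)-1,3-bis(3-methylbut-2-en-1-yl)benzene | CC(C)=CCc1cc(I)cc(CC=C(C)C)c1OCOC
A1 | alternative 1 | (2S)-4-[(tert-butyldimethylsilyl)oxy]-2-{4-[(tert-butyldimethylsilyl)oxy]-3,5-bis(3-methylbut-2-en-1-yl)phenyl}-7-(4,4,5,5-tetramethyl-1,3,2-dioxaborolan-2-yl)-5-(trimethylsilyl)chromane | CC(C)=CCc1cc([C@@H]2CC(O[Si](C)(C)C(C)(C)C)c3c([Si](C)(C)C)cc(B4OC(C)(C)C(C)(C)O4)cc3O2)cc(CC=C(C)C)c1O[Si](C)(C)C(C)(C)C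
A2 | alternative 1 | (1S)-1-{4-[(tert-butyldimethylsilyl)oxy]-3,5-bis(3-methylbut-2-en-1-yl)phenyl}-3-[(tert-butyldimethylsilyl)oxy]-5-(trimethylsilyl)pent-4-yn-1-yl ethynyl ether | CC(C)=CCc1cc([C@H](CC(O[Si](C)(C)C(C)(C)C)C#C[Si](C)(C)C)OC#C)cc(CC=C(C)C)c1O[Si](C)(C)C(C)(C)C
A3 | alternative 1 | 2-ethynyl-4,4,5,5-tetramethyl-1,3,2-dioxaborolane | C#CB1OC(C)(C)C(C)(C)O1
A4 | alternative 2 | (2S)-7-[(tert-butyldimethylsilyl)oxy]-2-{4-[(tert-butyldimethylsilyl)oxy]-3,5-bis(3-methylbut-2-en-1-yl)phenyl}-2,3-dihydro-4H-chromen-4-one | CC(C)=CCc1cc([C@@H]2CC(=O)c3ccc(O[Si](C)(C)C(C)(C)C)cc3O2)cc(CC=C(C)C)c1O[Si](C)(C)C(C)(C)C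
A5 | alternative 2 | racemic 7-[(tert-butyldimethylsilyl)oxy]-2-{4-[(tert-butyldimethylsilyl)oxy]-3,5-bis(3-methylbut-2-en-1-yl)phenyl}-4-methylidene-4H-1,3-benzodioxine | C=C1OC(c2cc(CC=C(C)C)c(O[Si](C)(C)C(C)(C)C)c(CC=C(C)C)c2)Oc2cc(O[Si](C)(C)C(C)(C)C)ccc21
A6 | alternative 3 | ethyl 4-hydroxy-3,5-bis(3-methylbut-2-en-1-yl)benzoate | CCOC(=O)c1cc(CC=C(C)C)c(O)c(CC=C(C)C)c1
A7 | alternative 3 | 2,10-dimethylundeca-2,9-dien-6-one | CC(C)=CCCC(=O)CCC=C(C)C
A8 | alternative 3 | ethyl 2-formyl-3-oxopropanoate | CCOC(=O)C(C=O)C=O
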